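The tetrahydrofuran ring is cut at O–C9' and C8–C8' (lignan numbering: C7 guaiacyl CH2, C8/C8' ring CH, C9/C9' ring OCH2, C7' syringyl carbinol). The feature exploited is that O–C9'–C8'–C7' becomes a β-alkoxy ketone once C7' is a carbonyl, while O–C9–C8 carrying a vinyl group is ring-opened butadiene monoxide. A single palladium-catalysed (3+2) cycloaddition of racemic 2-vinyloxirane with the O-benzyl syringyl vinyl ketone therefore forms both bonds, the ring and the trans C8/C8' pair in one enantiomeric series. Afterwards C7' is reduced under reagent control, and the vinyl group is shortened to C7 and arylated.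

Key step: step 4

Assumption: the sense of induction of the bisphosphine ligand in step 4 cannot be derived with certainty for this substrate pair. Both antipodes are equally available, and the route is written for the one that gives the drawn series, to be identified from the first run.

Step 1
Reactants: 1 syringaldehyde
Product: 2 4-(benzyloxy)-3,5-dimethoxybenzaldehyde
Conditions: BnBr, K2CO3, DMF, 60 °C
Reagents that add atoms: benzyl bromide, BrCc1ccccc1
Why: Williamson ether synthesis on the acidic para-formyl phenol, giving a benzyl ether that is inert to Grignard reagents, zerovalent palladium, boranes, OsO4 and fluoride and leaves only in the last step.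

Step 2
Reactants: 2 4-(benzyloxy)-3,5-dimethoxybenzaldehyde
Product: 3 rac-1-[4-(benzyloxy)-3,5-dimethoxyphenyl]prop-2-en-1-ol
Conditions: CH2=CHMgBr, THF, 0 °C; aqueous work-up
Reagents that add atoms: vinylmagnesium bromide, C=C[Mg]Br
Why: Grignard 1,2-addition to a non-enolisable aromatic aldehyde, in which the new carbinol centre is formed racemic and is erased by the following oxidation.

Step 3
Reactants: 3 rac-1-[4-(benzyloxy)-3,5-dimethoxyphenyl]prop-2-en-1-ol
Product: 4 1-[4-(benzyloxy)-3,5-dimethoxyphenyl]prop-2-en-1-one
Conditions: activated MnO2 (excess), CH2Cl2, rt; filtration, used at once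
Reagents that add atoms: none
Why: Selective MnO2 oxidation of a doubly activated (allylic and benzylic) alcohol under neutral heterogeneous conditions, so that simple filtration delivers the polymerisation-prone aryl vinyl ketone for immediate use.

Step 4
Reactants: 4 1-[4-(benzyloxy)-3,5-dimethoxyphenyl]prop-2-en-1-one; 5 rac-2-vinyloxirane (butadiene monoxide)
Product: 7 [(3S,4S)-4-ethenyloxolan-3-yl][4-(benzyloxy)-3,5-dimethoxyphenyl]methanone (trans), via cis adduct 6 (not isolated)
Conditions: Pd2(dba)3·CHCl3 (2.5 mol %), DACH-phenyl ligand [trans-N,N'-bis(2-diphenylphosphinobenzoyl)cyclohexane-1,2-diamine, 7.5 mol %, using the enantiomer that gives (3S,4S)-7], 5 (2 equiv), THF, 0 °C to rt, 4 added by syringe pump; then DBU (20 mol %), rt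
Reagents that add atoms: none
Why: Zerovalent palladium ionises the allylic C–O bond of 5 to a zwitterion that carries a primary alkoxide on C9 and a cationic η3-allyl unit starting at C8; the alkoxide adds to the unsubstituted β-carbon of 4 (O–C9') and the resulting aryl ketone enolate attacks the internal allyl carbon through C8' (C8–C8'), which frees the catalyst. The closest known reaction type is the palladium-catalysed formal (3+2) cycloaddition of vinyl epoxides with electron-poor alkenes, an oxa-Michael/intramolecular Tsuji–Trost cascade established for doubly activated acceptors, nitroalkenes and β-substituted enones, so an aryl vinyl ketone is a new member of a known substrate class. The tetrahydrofuran closes in a 5-exo mode at the branched allyl terminus, since attack at the distal CH2 would demand a seven-membered ring. C8 is fixed by the chiral ligand in this irreversible C–C bond formation, and both enantiomers of 5 converge because the diastereomeric allyl complexes exchange faces by η3–η1–η3 slippage at their unsubstituted CH2 terminus faster than they cyclise (dynamic kinetic asymmetric transformation). C8' is fixed thermodynamically relative to C8: its hydrogen is α to the ketone, so catalytic DBU converts the cis adduct 6 into the less congested trans isomer 7. The step needs conjugate rather than carbonyl addition and ring closure rather than enone oligomerisation; the sterically open CH2 terminus of 4 together with reversible hemiketal formation secures the first, and slow addition of 4 to excess 5 combined with the intramolecular nature of the allylation secures the second.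

Step 5
Reactants: 7 [(3S,4S)-4-ethenyloxolan-3-yl][4-(benzyloxy)-3,5-dimethoxyphenyl]methanone
Product: 8 (S)-[4-(benzyloxy)-3,5-dimethoxyphenyl][(3S,4S)-4-ethenyloxolan-3-yl]methanol
Conditions: (R)-2-methyl-CBS-oxazaborolidine (20 mol %), catecholborane, toluene, −78 to −40 °C; aqueous work-up
Reagents that add atoms: none
Why: Corey–Bakshi–Shibata reduction, in which the (R)-oxazaborolidine places the aryl group as the large substituent and delivers hydride in the sense that converts acetophenone into (S)-1-phenylethanol, setting C7' as S under reagent control against the modest Felkin–Anh bias of C8', while catecholborane at low temperature does not hydroborate the vinyl group and the non-basic medium leaves C8' untouched.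

Step 6
Reactants: 8 (S)-[4-(benzyloxy)-3,5-dimethoxyphenyl][(3S,4S)-4-ethenyloxolan-3-yl]methanol
Product: 9 tert-butyl{(S)-[4-(benzyloxy)-3,5-dimethoxyphenyl][(3S,4S)-4-ethenyloxolan-3-yl]methoxy}dimethylsilane
Conditions: TBSCl, imidazole, DMF, rt
Reagents that add atoms: tert-butyldimethylsilyl chloride, CC(C)(C)[Si](C)(C)Cl
Why: Standard silyl ether formation, which keeps O7' out of the sulfonylation and Grignard steps and blocks lactol formation with the C7 aldehyde, a sink that could otherwise drag C8 into the cis-fused series.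

Step 7
Reactants: 9 tert-butyl{(S)-[4-(benzyloxy)-3,5-dimethoxyphenyl][(3S,4S)-4-ethenyloxolan-3-yl]methoxy}dimethylsilane
Product: 12 [(3R,4S)-4-{(S)-[4-(benzyloxy)-3,5-dimethoxyphenyl][(tert-butyldimethylsilyl)oxy]methyl}oxolan-3-yl]methanol, via vicinal diol 10 (not isolated), via aldehyde 11 (not isolated)
Conditions: OsO4 (2 mol %), NaIO4, 2,6-lutidine, dioxane–H2O, rt; extraction; NaBH4, MeOH, 0 °C
Reagents that add atoms: sodium periodate, [Na+].[O-]I(=O)(=O)=O (terminal source of the C7 oxygen, relayed by OsO4, O=[Os](=O)(=O)=O)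
Why: Lemieux–Johnson cleavage (catalytic dihydroxylation and periodate glycol fission) followed by borohydride reduction excises the terminal carbon and turns the inner vinyl carbon into the C7 carbinol, osmium being chosen over ozone because it ignores the trialkoxyarene, while the lutidine buffer and prompt reduction of 11 guard the α-stereocentre C8, whose trans arrangement is in any case the favoured one.

Step 8
Reactants: 12 [(3R,4S)-4-{(S)-[4-(benzyloxy)-3,5-dimethoxyphenyl][(tert-butyldimethylsilyl)oxy]methyl}oxolan-3-yl]methanol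
Product: 13 [(3S,4S)-4-{(S)-[4-(benzyloxy)-3,5-dimethoxyphenyl][(tert-butyldimethylsilyl)oxy]methyl}oxolan-3-yl]methyl 4-methylbenzenesulfonate
Conditions: TsCl, Et3N, DMAP (cat.), CH2Cl2, 0 °C to rt
Reagents that add atoms: 4-toluenesulfonyl chloride, Cc1ccc(cc1)S(=O)(=O)Cl
Why: Sulfonate ester formation at the only free and unhindered primary hydroxyl group, with no stereocentre involved.

Step 9
Reactants: 14 4-bromo-2-methoxyphenol
Product: 15 1-(benzyloxy)-4-bromo-2-methoxybenzene
Conditions: BnBr, K2CO3, DMF, 60 °C
Reagents that add atoms: benzyl bromide, BrCc1ccccc1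
Why: Williamson ether synthesis that removes the acidic phenol proton so that the aryl bromide can be converted into a Grignard reagent.

Step 10
Reactants: 13 the tosylate of step 8; 15 1-(benzyloxy)-4-bromo-2-methoxybenzene
Product: 17 tert-butyl{(S)-[4-(benzyloxy)-3,5-dimethoxyphenyl][(3S,4S)-4-{[4-(benzyloxy)-3-methoxyphenyl]methyl}oxolan-3-yl]methoxy}dimethylsilane, via aryl Grignard reagent 16 (not isolated)
Conditions: 15 (3 equiv), Mg, THF, reflux; then 13, Li2CuCl4 (10 mol %), THF, −20 °C to rt; aqueous work-up
Reagents that add atoms: none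
Why: Copper-catalysed cross-coupling of an aryl Grignard reagent with a primary alkyl tosylate, an SN2-type displacement at C7 by the arylcuprate formed in situ that forms the C7–aryl bond without touching any stereocentre and tolerates silyl and benzyl ethers.

Step 11
Reactants: 17 the fully protected lignan of step 10
Product: 18 (S)-[4-(benzyloxy)-3,5-dimethoxyphenyl][(3S,4S)-4-{[4-(benzyloxy)-3-methoxyphenyl]methyl}oxolan-3-yl]methanol
Conditions: Bu4NF, THF, rt; aqueous work-up
Reagents that add atoms: none
Why: Fluoride-mediated silyl ether cleavage, done while both phenols are still benzylated so that no phenoxide can expel O7' through a para-quinone methide and scramble C7'.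

Step 12
Reactants: 18 the bis(benzyl ether) of step 11
Product: 19 4-[(S)-hydroxy{(3S,4S)-4-[(4-hydroxy-3-methoxyphenyl)methyl]oxolan-3-yl}methyl]-2,6-dimethoxyphenol (7'S,8S,8'S; target)
Conditions: H2 (1 atm), Pd/C (10 wt %), solid NaHCO3, EtOAc, rt, stopped at full conversion
Reagents that add atoms: none
Why: Catalytic hydrogenolysis, in which aryl benzyl ethers are cleaved far faster than a secondary benzylic alcohol as long as the medium is kept acid-free, so that stopping after uptake of two equivalents of hydrogen should preserve the C7' hydroxyl and its configuration.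

Compound list
1 | syringaldehyde (4-hydroxy-3,5-dimethoxybenzaldehyde) | COc1cc(C=O)cc(OC)c1O | starting material
2 | 4-(benzyloxy)-3,5-dimethoxybenzaldehyde | COc1cc(C=O)cc(OC)c1OCc1ccccc1 | intermediate
3 | rac-1-[4-(benzyloxy)-3,5-dimethoxyphenyl]prop-2-en-1-ol | C=CC(O)c1cc(OC)c(OCc2ccccc2)c(OC)c1 | intermediate
4 | 1-[4-(benzyloxy)-3,5-dimethoxyphenyl]prop-2-en-1-one | C=CC(=O)c1cc(OC)c(OCc2ccccc2)c(OC)c1 | intermediate
5 | rac-2-vinyloxirane (butadiene monoxide) | C=CC1CO1 | starting material
6 | cis adduct, [(3R,4S)-4-ethenyloxolan-3-yl][4-(benzyloxy)-3,5-dimethoxyphenyl]methanone | C=C[C@@H]1COC[C@@H]1C(=O)c1cc(OC)c(OCc2ccccc2)c(OC)c1 | intermediate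
7 | trans adduct, [(3S,4S)-4-ethenyloxolan-3-yl][4-(benzyloxy)-3,5-dimethoxyphenyl]methanone | C=C[C@@H]1COC[C@H]1C(=O)c1cc(OC)c(OCc2ccccc2)c(OC)c1 | intermediate
8 | (S)-[4-(benzyloxy)-3,5-dimethoxyphenyl][(3S,4S)-4-ethenyloxolan-3-yl]methanol | C=C[C@@H]1COC[C@H]1[C@H](O)c1cc(OC)c(OCc2ccccc2)c(OC)c1 | intermediate
9 | TBS ether of 8 | C=C[C@@H]1COC[C@H]1[C@H](O[Si](C)(C)C(C)(C)C)c1cc(OC)c(OCc2ccccc2)c(OC)c1 | intermediate
10 | vicinal diol from dihydroxylation of the vinyl group of 9 (both carbinol epimers) | OCC(O)[C@@H]1COC[C@H]1[C@H](O[Si](C)(C)C(C)(C)C)c1cc(OC)c(OCc2ccccc2)c(OC)c1 | intermediate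
11 | (3S,4S)-4-{(S)-[4-(benzyloxy)-3,5-dimethoxyphenyl][(tert-butyldimethylsilyl)oxy]methyl}oxolane-3-carbaldehyde | O=C[C@@H]1COC[C@H]1[C@H](O[Si](C)(C)C(C)(C)C)c1cc(OC)c(OCc2ccccc2)c(OC)c1 | intermediate
12 | [(3R,4S)-4-{(S)-[4-(benzyloxy)-3,5-dimethoxyphenyl][(tert-butyldimethylsilyl)oxy]methyl}oxolan-3-yl]methanol | OC[C@@H]1COC[C@H]1[C@H](O[Si](C)(C)C(C)(C)C)c1cc(OC)c(OCc2ccccc2)c(OC)c1 | intermediate
13 | 4-methylbenzenesulfonate (tosylate) of 12 | Cc1ccc(cc1)S(=O)(=O)OC[C@@H]1COC[C@H]1[C@H](O[Si](C)(C)C(C)(C)C)c1cc(OC)c(OCc2ccccc2)c(OC)c1 | intermediate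
14 | 4-bromo-2-methoxyphenol | COc1cc(Br)ccc1O | starting material
15 | 1-(benzyloxy)-4-bromo-2-methoxybenzene | COc1cc(Br)ccc1OCc1ccccc1 | intermediate
16 | [4-(benzyloxy)-3-methoxyphenyl]magnesium bromide | COc1cc([Mg]Br)ccc1OCc1ccccc1 | intermediate
17 | 7'-O-TBS, 4,4'-di-O-benzyl protected lignan (7'S,8S,8'S) | COc1cc(C[C@@H]2COC[C@H]2[C@H](O[Si](C)(C)C(C)(C)C)c2cc(OC)c(OCc3ccccc3)c(OC)c2)ccc1OCc1ccccc1 | intermediate
18 | 4,4'-di-O-benzyl lignan with free 7'-OH (7'S,8S,8'S) | COc1cc(C[C@@H]2COC[C@H]2[C@H](O)c2cc(OC)c(OCc3ccccc3)c(OC)c2)ccc1OCc1ccccc1 | intermediate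
19 | 4-[(S)-hydroxy{(3S,4S)-4-[(4-hydroxy-3-methoxyphenyl)methyl]oxolan-3-yl}methyl]-2,6-dimethoxyphenol | COc1cc(C[C@@H]2COC[C@H]2[C@H](O)c2cc(OC)c(O)c(OC)c2)ccc1O | target

Total step count: 12. Longest linear sequence: 11 steps (steps 1–8 and 10–12, from syringaldehyde).

Steps most likely to fail

Step 4.
- **What may go wrong:** Anionic oligomerisation of the vinyl ketone may outrun ring closure. The DBU equilibration may trigger β-elimination of the ring oxygen. The ligand may also discriminate poorly between the allyl faces.
- **Fallback:** It sets out from 2 and comes back at 9. The ring carbons are taken from a resolved lactone and the ether ring is closed last. (R)-4-Ethenyloxolan-2-one F1, a known building block obtainable enantiopure by classical resolution, is converted into its lithium enolate with LiN(SiMe3)2 in THF at −78 °C and added to aldehyde 2. The β-vinyl group steers the aldol reaction to the opposite ring face. Chromatography then separates the trans 7'S aldol adduct F2 from the trans 7'R aldol adduct F3, which is set aside. Silylation of F2 (TBSCl, imidazole, DMF) gives the silyl ether lactone F4, and LiAlH4 in THF reduces it to the 1,4-diol F5. Mitsunobu cyclodehydration (PPh3, DIAD, THF) closes the tetrahydrofuran to 9. Every operation is a standard reaction type, and step 5 is bypassed as well.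

Step 5.
- **What may go wrong:** The catalyst has to override the Felkin–Anh preference of C8', which points to the 7'R face, so facial selectivity may erode. Slow reduction of the hindered, electron-rich ketone could also let hydroboration of the vinyl group compete.
- **Fallback:** It sets out from 7 and comes back at 8. Substrate control is accepted and the centre is then inverted. LiBH(s-Bu)3 in THF at −78 °C should reduce 7 in the Felkin–Anh sense to the 7'R alcohol F6. Mitsunobu esterification with 4-nitrobenzoic acid (PPh3, DIAD, toluene, 0 °C) inverts C7' to the 7'S 4-nitrobenzoate F7. Methanolysis (K2CO3, MeOH, rt) releases 8.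

Step 10.
- **What may go wrong:** Displacement at the β-branched tosylate next to the bulky silyloxybenzyl group may be slow. That leaves time for biaryl homocoupling and sulfonate–bromide exchange.
- **Fallback:** It sets out from 13, uses 15, and comes back at 17. The polarity of the coupling is reversed. Finkelstein exchange (NaI, acetone, reflux) gives the primary iodide F8, and zinc insertion (Zn dust, LiCl, THF) gives the alkylzinc iodide F9. Negishi coupling of F9 with aryl bromide 15 (Pd(OAc)2, SPhos, THF, rt to 50 °C) gives 17.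

Further compounds
F1 | step 4 | (R)-4-ethenyloxolan-2-one | C=C[C@@H]1COC(=O)C1
F2 | step 4 | trans 7'S aldol adduct, (3R,4S)-3-{(S)-[4-(benzyloxy)-3,5-dimethoxyphenyl](hydroxy)methyl}-4-ethenyloxolan-2-one | C=C[C@@H]1COC(=O)[C@H]1[C@H](O)c1cc(OC)c(OCc2ccccc2)c(OC)c1
F3 | step 4 | trans 7'R aldol adduct, (3R,4S)-3-{(R)-[4-(benzyloxy)-3,5-dimethoxyphenyl](hydroxy)methyl}-4-ethenyloxolan-2-one | C=C[C@@H]1COC(=O)[C@H]1[C@@H](O)c1cc(OC)c(OCc2ccccc2)c(OC)c1
F4 | step 4 | silyl ether lactone (TBS ether of F2) | C=C[C@@H]1COC(=O)[C@H]1[C@H](O[Si](C)(C)C(C)(C)C)c1cc(OC)c(OCc2ccccc2)c(OC)c1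
F5 | step 4 | 1,4-diol, (2S,3S)-2-{(S)-[4-(benzyloxy)-3,5-dimethoxyphenyl][(tert-butyldimethylsilyl)oxy]methyl}-3-ethenylbutane-1,4-diol | C=C[C@H](CO)[C@@H](CO)[C@H](O[Si](C)(C)C(C)(C)C)c1cc(OC)c(OCc2ccccc2)c(OC)c1
F6 | step 5 | 7'R alcohol, (R)-[4-(benzyloxy)-3,5-dimethoxyphenyl][(3S,4S)-4-ethenyloxolan-3-yl]methanol | C=C[C@@H]1COC[C@H]1[C@@H](O)c1cc(OC)c(OCc2ccccc2)c(OC)c1
F7 | step 5 | 7'S 4-nitrobenzoate of 8 | C=C[C@@H]1COC[C@H]1[C@H](OC(=O)c1ccc(cc1)[N+](=O)[O-])c1cc(OC)c(OCc2ccccc2)c(OC)c1
F8 | step 10 | primary iodide corresponding to 13 | IC[C@@H]1COC[C@H]1[C@H](O[Si](C)(C)C(C)(C)C)c1cc(OC)c(OCc2ccccc2)c(OC)c1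
F9 | step 10 | alkylzinc iodide from F8 | I[Zn]C[C@@H]1COC[C@H]1[C@H](O[Si](C)(C)C(C)(C)C)c1cc(OC)c(OCc2ccccc2)c(OC)c1
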